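## Structural features

Agrimol B is a row of three benzene rings, A–CH2–B–CH2–C, joined only through two methylene bridges, and every ring carbon of all three rings is substituted. Ring B is a phloroglucinol whose three hydroxyls alternate with the two bridge carbons and the (S)-2-methylbutanoyl group. Rings A and C are identical: starting at the bridge-bearing carbon they carry OH, CH3, OCH3, butanoyl and OH, so the methoxy group lies between methyl and acyl and the bridge lies between two hydroxyls. The only stereocentre is the α-carbon of the ring B ketone; it has no stereogenic neighbour, but it is enolisable and is lost whenever base or strong acid reaches the ketone. Fragile elements are the free polyphenols (oxidation), the diarylmethane links between phloroglucinol rings (cleavage through quinone methides) and, in any carbinol-level intermediate, a benzylic oxygen ortho or para to a free phenol. The real difficulty is the regiospecific construction of the two hexasubstituted outer rings and their attachment to ring B without statistical methylene bridging. The plan exploits that the sequence C(CH2–ring B)–C(OH)–C(CH3)–C(OCH3)–C(acyl)–C(OH) of rings A and C is an isomer of a 3-substituted 4-methoxy-5-methyl-2-pyrone carrying a CH2CH2–ring B chain at C6: the lactone carbonyl becomes the hydroxyl carbon beside the acyl carbon, and the chain methylene next to the pyrone becomes the bridge-bearing ring carbon.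

## Logic of the disconnections

24 ⇒ 23. The seven aryl O–H bonds are traced back to O–CH2OCH3 bonds. Free phenols cannot pass through the oxidation or the organometallic steps, and on ring B the acetal oxygens are needed as directing groups for metalation. Nothing is gained in skeleton, but all polyphenol chemistry is pushed to the last step. The forward step must use acid mild enough for the methylene bridges and for the α-centre of the ketone.

23 ⇒ 22 ⇒ 21. No skeletal bond is cut; the three aryl C=O groups are taken back to C–OH and then to C–O–Si. A ketone on ring B would expose the stereocentre to every base, and ketones on the outer rings would, before aromatisation, offer the carbanion an aldol route to a benzoate. The forward order must be desilylation first (basic, no ketone present) and then a non-enolising oxidation.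

21 ⇒ 20. The four O–CH2OCH3 bonds on rings A and C are cut. The outer rings are born as free resorcinols in 20, and these must be capped before any benzylic oxygen is unmasked or any oxidant is used. The forward step has to alkylate hindered phenols quickly and without long-lived phenoxides.

20 ⇒ 18 (through 19). In each outer ring the bond between the bridge-bearing carbon and the hydroxyl carbon beside the carbinol-bearing carbon is cut, and the carbonyl so freed is closed as a lactone onto the oxygen of the other hydroxyl carbon. Two benzene rings become two 2-pyrones, whose substitution pattern is fixed by simple enolate chemistry. The forward step demands carbon acylation by a singly activated ketone enolate, twice, in competition with reversible reclosure to the pyrone.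

18 ⇒ 17 ⇒ 7 + 15. The CH2–CH2 bond of each arm is cut (as C=C in 17). This is the most convergent place, it uses the vinylogous acidity of the 6-methyl group of 7, and it gives two identical nucleophiles and one two-fold electrophile. The electrophilic carbon is held as an aldehyde in 15 because a 2,4,6-trialkoxybenzyl halide would ionise. The forward steps demand a double vinylogous aldol condensation at hindered aldehydes and hydrogenation of the exocyclic alkenes only.

15 ⇒ 13 ⇒ 9 + 11. The two aryl–CHO bonds and the aryl–carbinol bond are cut. All three carbon substituents of ring B then come from metalation between acetal oxygens, without Friedel–Crafts chemistry, and the stereocentre enters at the carbinol level. The forward addition must be faster than enolisation of 11, and the second formylation must tolerate the first formyl group.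

9 ⇒ 8 and 11 ⇒ 10. Three O–CH2OCH3 bonds and one oxidation level are removed, which reaches two commercial compounds. The oxidation to 11 must not touch the α-centre.

7 ⇒ 4 + 5. The bond between pyrone C3 and the carbinol carbon is cut, together with the O–Si bond. C3–H is the kinetic metalation site, and 5 brings the whole butanoyl chain at the carbinol level. The forward step must metalate C3 and not the 6-methyl group.

4 ⇒ 3 ⇒ 2 ⇒ 1. The O–CH3 bond, the lactone C–O bond and the C–CO2H bond are cut in turn, which reaches a commercial β-diketone. The forward carboxylation must occur at the terminal carbon of the dianion, and the methylation at the 4-oxygen.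

## Other disconnections considered

Alternative 1: The cut lies on ring B, through the aryl C–O bond of one hydroxyl and the aryl–carbonyl bond on the neighbouring carbon. Forward, a fluoride source would release the aryne from the silylaryl triflate A2. The carboxylate of (S)-2-methylbutanoic acid A3 would add to the aryne carbon remote from the flanking benzyloxy group, and the aryl anion would take the acyl group from oxygen to give the ortho-hydroxyaryl ketone A1.
- In favour: insertion of arynes into the C–O bond of carboxylic acids is an established reaction type, whereas the ring transformation of the chosen plan is not; on precedent this alternative is the better one. It places the chiral acyl group and its neighbouring hydroxyl regiospecifically without a Lewis acid and without an enolate. The benzyl ethers of A1 could be removed at the end by neutral hydrogenolysis, which would be gentler on the α-centre than the acidic last step of the chosen plan; on this point it is also the better one.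
- Against: the step forms one C–C bond and no ring, on the least demanding ring. α-Branched aliphatic acids are the weaker partners in this insertion because simple O-arylation competes. A2 itself needs several steps. A1 still lacks both bridges and both hexasubstituted outer rings, which would have to be attached by electrophilic methylene bridging, and the enolisable ketone would be exposed in all later steps.
- Comparison: on structure, the chosen plan builds two rings where this builds none. On mechanism, the alternative is safer. On step economy, the chosen plan installs the same acyl carbon in two steps (6 and 7) and solves the outer rings as well, so it is shorter overall.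

Alternative 2: The cut removes from each outer ring the C(OH)–C(CH3) bond and the C(OCH3)–C(carbinol) bond, so that the two alkyne carbons of 1-methoxypropyne A5 are excised and ring B is left with two cyclobutenone-bearing methylene arms. Forward, each 4-substituted 3-siloxycyclobutenone would open thermally to a vinylketene, add the ynol ether A5 with the polarity-controlled regiochemistry, and pass through 4π opening and 6π closure to give A4 in a two-fold Danheiser benzannulation.
- In favour: like the chosen step it makes both outer rings at once, and it forms four C–C bonds where the chosen step forms two; in bond count it is the better one. The reaction type is known and runs without base, so no phenoxide arises next to a benzylic silyl ether and the ring B ketone sees only heat; on mechanism it is also the safer one. The two new phenols emerge differentiated.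
- Against: the substrate has no short synthesis. Each fully substituted 3-siloxycyclobutenone carries an enolisable stereogenic C4, must be made by a ketene cycloaddition, and must then be joined to ring B through the kind of labile ring B benzylic electrophile that the chosen plan avoids. The vinylketenes are tetrasubstituted, the cycloaddition is crowded, and A5 is volatile and must be prepared.
- Comparison: the structural gain is equal or higher and the precedent is better. Step economy and accessibility of the precursor are clearly worse than for 18, whose arms come from 7 in four steps.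

Alternative 3: The cut goes through ring B itself, which is split into a cyclobutenone carrying one outer arylmethyl group (fragment 1) and a siloxyalkyne carrying the other (fragment 2). Forward, the vinylketene from fragment 1 would add fragment 2, and 4π opening and 6π closure would give the phenol A6 with both arylmethyl groups and three oxygens in place and one free ring carbon.
- In favour: it is the most convergent of the plans, since two elaborate halves are joined in the ring-forming step and ring B is made last; in convergence it is the better one. The reaction type is known and base-free, and no benzylic electrophile on ring B is ever needed.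
- Against: the key step does not address the real difficulty. Both hexasubstituted outer rings must first be made by other means and then converted into two different coupling partners. A6 lacks the chiral acyl group, which would have to be introduced last at the free carbon by Friedel–Crafts or Fries chemistry with an α-branched, racemisable acyl donor on an acid-sensitive bis(diarylmethane).
- Comparison: on structure it closes one ring against two. On mechanism it is better precedented. On step economy it is the longest plan, because the outer rings cost a separate synthesis.

Key step: step 11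

**Remarks on the chemistry (assumptions and corrections)**

- The ring-opened enoate in which ester and keto chain stay cis is the E isomer by the sequence rules (CO2CH3 outranks the carbinol carbon, OCH3 outranks carbon); 19 is drawn so.
- The three carbinol centres form without control and are carried as mixtures; all become ketones in step 14, so only the (S)-centre matters.
- 2,4,6-Trialkoxybenzyl bromides ionise too easily to be isolated as bis-electrophiles, so the two-carbon links of 18 are made from a stable ring B dialdehyde by aldol condensation and hydrogenation.
- A phenol ortho or para to a benzylic carbinol or its silyl ether loses the benzylic oxygen through a quinone methide and is attacked by oxidants, so the four new phenols of 20 are capped before desilylation and oxidation; crude 20 is carried on at once.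
- (S)-2-Methylbutan-1-ol is taken as the commercial source of the stereocentre, because its aldehyde delivers the ring B side chain directly at the carbinol level.

## Steps

Step 1
Reactants: 1 3-methylpentane-2,4-dione
Product: 2 4-methyl-3,5-dioxohexanoic acid
Conditions: LiN(i-Pr)2 (2.2 equiv), THF, −78 → 0 °C; CO2, −78 °C; aq HCl, 0 °C
Reagents that add atoms: carbon dioxide, O=C=O
Why: The β-diketone dianion (C3 deprotonated first, then a terminal methyl) is carboxylated at the more basic terminal carbon, the standard dianion carboxylation; the acid is kept cold and used at once to avoid decarboxylation.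

Step 2
Reactants: 2 4-methyl-3,5-dioxohexanoic acid
Product: 3 4-hydroxy-5,6-dimethyl-2H-pyran-2-one
Conditions: 1,1′-carbonyldiimidazole, THF, 25 °C; aq HCl
Reagents that add atoms: none
Why: The acid is activated as its acyl imidazole and the enol oxygen of the C5 ketone closes the lactone, the usual cyclisation of 3,5-dioxo acids to 4-hydroxy-2-pyrones.

Step 3
Reactants: 3 4-hydroxy-5,6-dimethyl-2H-pyran-2-one
Product: 4 4-methoxy-5,6-dimethyl-2H-pyran-2-one
Conditions: Me2SO4, K2CO3, acetone, reflux
Reagents that add atoms: dimethyl sulfate, COS(=O)(=O)OC
Why: O-Methylation of the vinylogous acid under these conditions is known to favour the 4-methoxy-2-pyrone over the isomeric 2-methoxy-4-pyrone.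

Step 4
Reactants: 4 4-methoxy-5,6-dimethyl-2H-pyran-2-one; 5 butanal
Product: 7 3-[1-(tert-butyldimethylsilyloxy)butyl]-4-methoxy-5,6-dimethyl-2H-pyran-2-one (racemic), via lithium alkoxide of the C3 carbinol 6 (not isolated)
Conditions: n-BuLi, THF, −78 °C; 5, −78 °C; TBSOTf, −78 → 0 °C
Reagents that add atoms: tert-butyldimethylsilyl trifluoromethanesulfonate (TBSOTf), CC(C)(C)[Si](C)(C)OS(=O)(=O)C(F)(F)F
Why: n-BuLi at −78 °C removes the C3 hydrogen between the lactone carbonyl and the methoxy group (kinetic directed lithiation of 4-methoxy-2-pyrones), the vinyllithium adds to the aldehyde, and the lithium alkoxide is silylated in the flask. The new carbinol centre is racemic and is later oxidised.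

Step 5
Reactants: 8 phloroglucinol (benzene-1,3,5-triol)
Product: 9 1,3,5-tris(methoxymethoxy)benzene
Conditions: NaH, MOMCl, DMF, 0 → 25 °C
Reagents that add atoms: chloromethyl methyl ether (MOMCl), COCCl
Why: Exhaustive O-alkylation of the sodium phenoxide with the hard electrophile MOMCl (Williamson-type acetal formation); the three acetal oxygens later direct every metalation on ring B.

Step 6
Reactants: 10 (S)-2-methylbutan-1-ol
Product: 11 (S)-2-methylbutanal
Conditions: TEMPO (cat.), KBr (cat.), NaOCl, NaHCO3, CH2Cl2/H2O, 0 °C
Reagents that add atoms: none
Why: The nitroxyl-catalysed hypochlorite oxidation stops at the aldehyde under buffered two-phase conditions that do not enolise it; the aldehyde is kept cold and used directly so that the (S)-centre is retained.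

Step 7
Reactants: 9 1,3,5-tris(methoxymethoxy)benzene; 11 (S)-2-methylbutanal
Product: 13 tert-butyl{(2S)-2-methyl-1-[2,4,6-tris(methoxymethoxy)phenyl]butoxy}dimethylsilane (both C1 epimers), via lithium alkoxide of the ring B carbinol 12 (not isolated)
Conditions: n-BuLi, THF, 0 °C; 11, −78 °C; TBSOTf, −78 → 0 °C
Reagents that add atoms: tert-butyldimethylsilyl trifluoromethanesulfonate (TBSOTf), CC(C)(C)[Si](C)(C)OS(=O)(=O)C(F)(F)F
Why: Directed ortho-metalation between two acetal oxygens gives the aryllithium, which adds to the aldehyde at −78 °C faster than it enolises it; the hindered alkoxide is capped as the silyl ether. The (S)-centre comes unchanged from 10, and the new carbinol centre is uncontrolled and later oxidised.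

Step 8
Reactants: 13 tert-butyl{(2S)-2-methyl-1-[2,4,6-tris(methoxymethoxy)phenyl]butoxy}dimethylsilane
Product: 15 5-[(2S)-1-(tert-butyldimethylsilyloxy)-2-methylbutyl]-2,4,6-tris(methoxymethoxy)benzene-1,3-dicarbaldehyde, via lithium α-amino alkoxide of the monoaldehyde 14 (not isolated)
Conditions: n-BuLi, TMEDA, THF, 0 °C; DMF, −78 °C; n-BuLi, −78 → 0 °C; DMF, −78 → 0 °C; H2O
Reagents that add atoms: N,N-dimethylformamide (DMF), CN(C)C=O
Why: Each remaining ring hydrogen lies between two acetal oxygens and is removed by n-BuLi (directed ortho-metalation and formylation). After the first formylation the aldehyde stays masked as its lithium α-amino alkoxide, which tolerates the second metalation, so both formyl groups enter in one flask.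

Step 9
Reactants: 7 3-[1-(tert-butyldimethylsilyloxy)butyl]-4-methoxy-5,6-dimethyl-2H-pyran-2-one (2.2 equiv); 15 ring B dialdehyde
Product: 17 bis(styrylpyrone): 15 in which each formyl group has become an (E)-2-{3-[1-(tert-butyldimethylsilyloxy)butyl]-4-methoxy-5-methyl-2-oxo-2H-pyran-6-yl}ethenyl group, via dilithium bis(aldolate) 16 (not isolated)
Conditions: LiN(i-Pr)2, THF, −78 °C; 15, −78 °C; MsCl, Et3N, −78 → 25 °C
Reagents that add atoms: none
Why: LiN(i-Pr)2 deprotonates 7 only at the 6-methyl group, whose anion is a fully conjugated trienolate (the 5-methyl anion is cross-conjugated), and this anion adds to both aldehydes (vinylogous aldol). Mesylation of the electron-rich benzylic alkoxides triggers elimination to the E-alkenes, as in the aldol condensations used for 6-styryl-4-methoxy-2-pyrones.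

Step 10
Reactants: 17 bis(styrylpyrone)
Product: 18 ring B tris(methoxymethyl) ether with the silyl-protected (2S)-2-methylbutyl carbinol and two 2-{3-[1-(tert-butyldimethylsilyloxy)butyl]-4-methoxy-5-methyl-2-oxo-2H-pyran-6-yl}ethyl arms
Conditions: H2 (1 atm), Pd on carbon, EtOAc, 25 °C
Reagents that add atoms: none
Why: Heterogeneous hydrogenation saturates the disubstituted exocyclic alkenes and leaves the tetrasubstituted pyrone double bonds and the silyl and acetal ethers, as in the known reduction of 6-styryl-2-pyrones to 6-(2-arylethyl)-2-pyrones.

Step 11
Reactants: 18 bis(pyranylethyl) ring B compound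
Product: 20 bridged trimer: ring B unit of 18 in which each arm has become a 3-[1-(tert-butyldimethylsilyloxy)butyl]-2,6-dihydroxy-4-methoxy-5-methylbenzyl group, via ring-opened bis(keto enoate) 19 (not isolated)
Conditions: NaOMe (8 equiv), MeOH/THF, argon, 0 → 45 °C; AcOH, −20 °C; pH 7 buffer; crude product used at once
Reagents that add atoms: none
Why: Proposed new method: methoxide adds to each lactone carbonyl and the ring opens at the acyl–oxygen bond to the 3-methoxy-5-oxo-2-enoate 19 (E by the sequence rules, ester and keto chain still cis as in the pyrone); the small equilibrium share of the ketone enolate on the methylene side then attacks the ester carbonyl, methoxide leaves, and the 5-methoxycyclohex-4-ene-1,3-dione so formed tautomerises to the resorcinol, whose deprotonation makes the sequence irreversible while opening and reclosure of the pyrone stay reversible. The closest known reaction types are the alkoxide-mediated Claisen cyclisation of 5-oxo esters to cyclohexane-1,3-diones, the Mg(OMe)2-mediated recyclisation of 6-(2-oxoalkyl)-4-hydroxy-2-pyrones to acylphloroglucinols and carbanion-induced 2-pyranone-to-benzene ring transformations; new here is that the attacking carbon is activated by a single ketone and that the ester is a hindered vinylogous carbonate. Rings A and C each close in the 6-(enolendo)-exo-trig mode. No stereocentre is created: the transient centre at the methyl-bearing carbon and the alkene geometry vanish on aromatisation, and the (S)-centre cannot epimerise because its neighbour is a silyl-protected carbinol carbon without acidic hydrogen. The selectivity needed is C-acylation from the methylene enolate; the more acidic hydrogen on the methyl-bearing carbon leads only to a dienolate that recloses through oxygen to the pyrone or would have to form a four-membered ring, and with all acyl groups held at the carbinol level no ketone is present that could divert the carbanion into an aldol closure to a benzoate or consume base. Temperature and time are kept to the minimum and the mixture is neutralised cold, because the product phenoxides stand ortho and para to benzylic silyl ethers.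

Step 12
Reactants: 20 bridged trimer with four free outer-ring phenols
Product: 21 tetrakis(methoxymethyl) ether of 20 (all seven phenolic oxygens as methoxymethyl ethers; three silyl-protected carbinols)
Conditions: MOMCl, i-Pr2NEt, CH2Cl2, 0 → 25 °C
Reagents that add atoms: chloromethyl methyl ether (MOMCl), COCCl
Why: Williamson-type acetal formation on the four hindered phenols under amine base. It is done before any carbinol is unmasked, so that no free phenol later stands ortho or para to a benzylic hydroxyl or meets an oxidant.

Step 13
Reactants: 21 heptakis(methoxymethyl) tris(silyl ether)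
Product: 22 triol: 21 with the three silyl ethers replaced by secondary benzylic hydroxyls
Conditions: Bu4NF, THF, 25 → 50 °C
Reagents that add atoms: none
Why: Fluoride cleaves the three Si–O bonds (desilylation). With every phenol capped the alkoxides cannot expel oxygen as quinone methides, and no ketone is yet present, so the basic medium cannot touch the (S)-centre.

Step 14
Reactants: 22 triol
Product: 23 triketone: heptakis(methoxymethyl) ether of agrimol B with the (S)-2-methylbutanoyl group on ring B and a butanoyl group on each outer ring
Conditions: Dess–Martin periodinane, pyridine, CH2Cl2, 0 → 25 °C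
Reagents that add atoms: none
Why: Dess–Martin oxidation turns the three hindered secondary benzylic alcohols into aryl ketones under buffered, non-enolising conditions, so the (S)-centre next to the new ring B ketone is kept.

Step 15
Reactants: 23 heptakis(methoxymethyl) triketone
Product: 24 agrimol B, (S)
Conditions: HCl (1.25 M in MeOH), 25 → 40 °C
Reagents that add atoms: none
Why: Acid-catalysed transacetalisation to methanol removes all seven aryl methoxymethyl ethers. Dilute acid, low temperature and short exposure are chosen because the methylene bridges and the α-centre are acid-sensitive, and no ring carbon is free to react with the formaldehyde acetal released.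

## Compound list

1 | 3-methylpentane-2,4-dione | CC(=O)C(C)C(C)=O | starting material
2 | 4-methyl-3,5-dioxohexanoic acid | CC(=O)C(C)C(=O)CC(=O)O | intermediate
3 | 4-hydroxy-5,6-dimethyl-2H-pyran-2-one | Cc1oc(=O)cc(O)c1C | intermediate
4 | 4-methoxy-5,6-dimethyl-2H-pyran-2-one | COc1cc(=O)oc(C)c1C | intermediate
5 | butanal | CCCC=O | starting material
6 | lithium 1-(4-methoxy-5,6-dimethyl-2-oxo-2H-pyran-3-yl)butan-1-olate (racemic, not isolated) | [Li+].CCCC([O-])c1c(OC)c(C)c(C)oc1=O | intermediate
7 | 3-[1-(tert-butyldimethylsilyloxy)butyl]-4-methoxy-5,6-dimethyl-2H-pyran-2-one (racemic) | CCCC(O[Si](C)(C)C(C)(C)C)c1c(OC)c(C)c(C)oc1=O | intermediate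
8 | phloroglucinol (benzene-1,3,5-triol) | Oc1cc(O)cc(O)c1 | starting material
9 | 1,3,5-tris(methoxymethoxy)benzene | COCOc1cc(OCOC)cc(OCOC)c1 | intermediate
10 | (S)-2-methylbutan-1-ol | CC[C@H](C)CO | starting material
11 | (S)-2-methylbutanal | CC[C@H](C)C=O | intermediate
12 | lithium (2S)-2-methyl-1-[2,4,6-tris(methoxymethoxy)phenyl]butan-1-olate (both C1 epimers, not isolated) | [Li+].CC[C@H](C)C([O-])c1c(OCOC)cc(OCOC)cc1OCOC | intermediate
13 | tert-butyl{(2S)-2-methyl-1-[2,4,6-tris(methoxymethoxy)phenyl]butoxy}dimethylsilane (both C1 epimers) | CC[C@H](C)C(O[Si](C)(C)C(C)(C)C)c1c(OCOC)cc(OCOC)cc1OCOC | intermediate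
14 | lithium {3-[(2S)-1-(tert-butyldimethylsilyloxy)-2-methylbutyl]-2,4,6-tris(methoxymethoxy)phenyl}(dimethylamino)methanolate (not isolated) | [Li+].CC[C@H](C)C(O[Si](C)(C)C(C)(C)C)c1c(OCOC)cc(OCOC)c(C([O-])N(C)C)c1OCOC | intermediate
15 | 5-[(2S)-1-(tert-butyldimethylsilyloxy)-2-methylbutyl]-2,4,6-tris(methoxymethoxy)benzene-1,3-dicarbaldehyde | CC[C@H](C)C(O[Si](C)(C)C(C)(C)C)c1c(OCOC)c(C=O)c(OCOC)c(C=O)c1OCOC | intermediate
16 | dilithium bis(aldolate) from 15 and two molecules of 7 (each formyl carbon now a lithium carbinolate bearing the pyran-6-ylmethyl group; not isolated) | [Li+].[Li+].CC[C@H](C)C(O[Si](C)(C)C(C)(C)C)c1c(OCOC)c(C([O-])Cc2oc(=O)c(C(O[Si](C)(C)C(C)(C)C)CCC)c(OC)c2C)c(OCOC)c(C([O-])Cc2oc(=O)c(C(O[Si](C)(C)C(C)(C)C)CCC)c(OC)c2C)c1OCOC | intermediate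
17 | 1-[(2S)-1-(tert-butyldimethylsilyloxy)-2-methylbutyl]-2,4,6-tris(methoxymethoxy)-3,5-bis[(E)-2-{3-[1-(tert-butyldimethylsilyloxy)butyl]-4-methoxy-5-methyl-2-oxo-2H-pyran-6-yl}ethenyl]benzene | CC[C@H](C)C(O[Si](C)(C)C(C)(C)C)c1c(OCOC)c(/C=C/c2oc(=O)c(C(O[Si](C)(C)C(C)(C)C)CCC)c(OC)c2C)c(OCOC)c(/C=C/c2oc(=O)c(C(O[Si](C)(C)C(C)(C)C)CCC)c(OC)c2C)c1OCOC | intermediate
18 | 1-[(2S)-1-(tert-butyldimethylsilyloxy)-2-methylbutyl]-2,4,6-tris(methoxymethoxy)-3,5-bis(2-{3-[1-(tert-butyldimethylsilyloxy)butyl]-4-methoxy-5-methyl-2-oxo-2H-pyran-6-yl}ethyl)benzene (carbinol centres unspecified) | CC[C@H](C)C(O[Si](C)(C)C(C)(C)C)c1c(OCOC)c(CCc2oc(=O)c(C(O[Si](C)(C)C(C)(C)C)CCC)c(OC)c2C)c(OCOC)c(CCc2oc(=O)c(C(O[Si](C)(C)C(C)(C)C)CCC)c(OC)c2C)c1OCOC | intermediate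
19 | ring-opened bis(keto enoate): each arm is CH2CH2–C(=O)–CH(CH3)–C(OCH3)=C(CO2CH3)–CH(OSi)C3H7 with the E alkene (ester cis to the keto chain; not isolated) | CC[C@H](C)C(O[Si](C)(C)C(C)(C)C)c1c(OCOC)c(CCC(=O)C(C)/C(OC)=C(\C(=O)OC)C(O[Si](C)(C)C(C)(C)C)CCC)c(OCOC)c(CCC(=O)C(C)/C(OC)=C(\C(=O)OC)C(O[Si](C)(C)C(C)(C)C)CCC)c1OCOC | intermediate
20 | 1-[(2S)-1-(tert-butyldimethylsilyloxy)-2-methylbutyl]-2,4,6-tris(methoxymethoxy)-3,5-bis{3-[1-(tert-butyldimethylsilyloxy)butyl]-2,6-dihydroxy-4-methoxy-5-methylbenzyl}benzene | CC[C@H](C)C(O[Si](C)(C)C(C)(C)C)c1c(OCOC)c(Cc2c(O)c(C)c(OC)c(C(O[Si](C)(C)C(C)(C)C)CCC)c2O)c(OCOC)c(Cc2c(O)c(C)c(OC)c(C(O[Si](C)(C)C(C)(C)C)CCC)c2O)c1OCOC | intermediate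
21 | tetrakis(methoxymethyl) ether of 20 | CC[C@H](C)C(O[Si](C)(C)C(C)(C)C)c1c(OCOC)c(Cc2c(OCOC)c(C)c(OC)c(C(O[Si](C)(C)C(C)(C)C)CCC)c2OCOC)c(OCOC)c(Cc2c(OCOC)c(C)c(OC)c(C(O[Si](C)(C)C(C)(C)C)CCC)c2OCOC)c1OCOC | intermediate
22 | triol from 21 (three free secondary benzylic hydroxyls, seven methoxymethyl ethers) | CC[C@H](C)C(O)c1c(OCOC)c(Cc2c(OCOC)c(C)c(OC)c(C(O)CCC)c2OCOC)c(OCOC)c(Cc2c(OCOC)c(C)c(OC)c(C(O)CCC)c2OCOC)c1OCOC | intermediate
23 | heptakis(methoxymethyl) ether of agrimol B, (S) | CC[C@H](C)C(=O)c1c(OCOC)c(Cc2c(OCOC)c(C)c(OC)c(C(=O)CCC)c2OCOC)c(OCOC)c(Cc2c(OCOC)c(C)c(OC)c(C(=O)CCC)c2OCOC)c1OCOC | intermediate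
24 | agrimol B, (S) | CCCC(=O)c1c(O)c(Cc2c(O)c(Cc3c(O)c(C)c(OC)c(C(=O)CCC)c3O)c(O)c(C(=O)[C@@H](C)CC)c2O)c(O)c(C)c1OC | target

## Step count and least certain steps

Total: 15 steps. Longest linear sequence: 11 steps (steps 1–4 and 9–15, from 1).

**Step 11 (key step).** Two processes are most likely to spoil it. First, the ring-opened keto enoate may simply reclose to the pyrone faster than the less acidic methylene is enolised, or may fragment by retro-Claisen attack of methoxide on the ketone. Second, once a ring has aromatised, its phenoxide may expel the benzylic silanolate (quinone methide formation), followed by methanol addition or tautomerisation to a vinylphenol. The fallback uses known chemistry, sets out from 8 and returns at 24: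
- Friedel–Crafts acylation of 8 with (S)-2-methylbutanoyl chloride and AlCl3 would give (S)-2-methyl-1-(2,4,6-trihydroxyphenyl)butan-1-one F1.
- A double Mannich reaction with N,N-dimethylmethyleneiminium iodide would give the 3,5-bis(dimethylaminomethyl) derivative F2.
- In parallel, commercial 2-methylbenzene-1,3,5-triol F3 would be acylated with butanoyl chloride and AlCl3 to 1-(2,4,6-trihydroxy-3-methylphenyl)butan-1-one F4.
- The two less hindered phenols of F4 would be protected (MOMCl, i-Pr2NEt) to give 1-[2-hydroxy-4,6-bis(methoxymethoxy)-3-methylphenyl]butan-1-one F5.
- The remaining chelated phenol would be methylated (Me2SO4, K2CO3) to 1-[2-methoxy-4,6-bis(methoxymethoxy)-3-methylphenyl]butan-1-one F6, and the acetals removed (HCl, MeOH) to give 1-(4,6-dihydroxy-2-methoxy-3-methylphenyl)butan-1-one F7, whose only free ring carbon lies between the two hydroxyls.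
- Heating F2 with an excess of F7 in dioxane would release the ortho-quinone methide of ring B twice, and F7 would add through its free carbon to give 24. This is the classical Mannich-base route to methylene-bridged acylphloroglucinols.

**Step 4.** Deprotonation may go to the 6-methyl group, or n-BuLi may add to the lactone carbonyl, instead of metalation at C3. The fallback sets out from 4 and returns at 7. Bromination with N-bromosuccinimide in MeCN would give 3-bromo-4-methoxy-5,6-dimethyl-2H-pyran-2-one F8. Halogen–metal exchange with i-PrMgCl·LiCl in THF at −40 °C, addition of 5 and silylation with TBSOTf would give 7 with the position of the metal fixed by the halogen.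

**Step 8.** The lithium α-amino alkoxide may collapse before the second metalation, so that n-BuLi adds to the freed aldehyde, or the second metalation may stay incomplete. The fallback sets out from 13 and returns at 15. Two-fold bromination with N-bromosuccinimide in MeCN at 0 °C would give the 3,5-dibromo derivative F9. Double bromine–lithium exchange with t-BuLi in THF at −78 °C and quenching with DMF would give 15.

**Step 9.** Addition to the hindered, electron-rich aldehydes may be slow or reverse by retro-aldol cleavage, and the reaction may stop after one condensation. The fallback sets out from 15, returns at 18, and so bypasses 17 and step 10. Reduction with NaBH4 would give the bis(hydroxymethyl) compound F10. Appel bromination (CBr4, PPh3, 2,6-lutidine, −20 °C) would give the bis(bromomethyl) compound F11, which would be used cold and crude because of its lability. Alkylation of the 6-lithiomethyl derivative of 7 (LiN(i-Pr)2, THF/DMPU, −78 °C) with F11 would give 18 directly.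

**Step 15.** Acid may enolise the ring B ketone (epimerisation) or protonate a ring carbon and cleave a methylene bridge before all seven acetals are gone. The fallback sets out from 23 and returns at 24. Treatment with TMSOTf and 2,2′-bipyridyl in CH2Cl2 at 0 °C would exchange each aryl methoxymethyl ether for a trimethylsilyl ether without Brønsted acid, giving the heptakis(trimethylsilyl) ether of agrimol B F12. Neutral hydrolysis in aqueous methanol would then give 24.

## Further compounds

F1 | step 11 | (S)-2-methyl-1-(2,4,6-trihydroxyphenyl)butan-1-one | CC[C@H](C)C(=O)c1c(O)cc(O)cc1O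
F2 | step 11 | (S)-1-{3,5-bis[(dimethylamino)methyl]-2,4,6-trihydroxyphenyl}-2-methylbutan-1-one | CC[C@H](C)C(=O)c1c(O)c(CN(C)C)c(O)c(CN(C)C)c1O
F3 | step 11 | 2-methylbenzene-1,3,5-triol | Cc1c(O)cc(O)cc1O
F4 | step 11 | 1-(2,4,6-trihydroxy-3-methylphenyl)butan-1-one | CCCC(=O)c1c(O)c(C)c(O)cc1O
F5 | step 11 | 1-[2-hydroxy-4,6-bis(methoxymethoxy)-3-methylphenyl]butan-1-one | CCCC(=O)c1c(O)c(C)c(OCOC)cc1OCOC
F6 | step 11 | 1-[2-methoxy-4,6-bis(methoxymethoxy)-3-methylphenyl]butan-1-one | CCCC(=O)c1c(OC)c(C)c(OCOC)cc1OCOC
F7 | step 11 | 1-(4,6-dihydroxy-2-methoxy-3-methylphenyl)butan-1-one | CCCC(=O)c1c(OC)c(C)c(O)cc1O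
F8 | step 4 | 3-bromo-4-methoxy-5,6-dimethyl-2H-pyran-2-one | COc1c(Br)c(=O)oc(C)c1C
F9 | step 8 | {(2S)-1-[3,5-dibromo-2,4,6-tris(methoxymethoxy)phenyl]-2-methylbutoxy}(tert-butyl)dimethylsilane | CC[C@H](C)C(O[Si](C)(C)C(C)(C)C)c1c(OCOC)c(Br)c(OCOC)c(Br)c1OCOC
F10 | step 9 | {5-[(2S)-1-(tert-butyldimethylsilyloxy)-2-methylbutyl]-2,4,6-tris(methoxymethoxy)-1,3-phenylene}dimethanol | CC[C@H](C)C(O[Si](C)(C)C(C)(C)C)c1c(OCOC)c(CO)c(OCOC)c(CO)c1OCOC
F11 | step 9 | {(2S)-1-[3,5-bis(bromomethyl)-2,4,6-tris(methoxymethoxy)phenyl]-2-methylbutoxy}(tert-butyl)dimethylsilane | CC[C@H](C)C(O[Si](C)(C)C(C)(C)C)c1c(OCOC)c(CBr)c(OCOC)c(CBr)c1OCOC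
F12 | step 15 | heptakis(trimethylsilyl) ether of agrimol B, (S) | CCCC(=O)c1c(O[Si](C)(C)C)c(Cc2c(O[Si](C)(C)C)c(Cc3c(O[Si](C)(C)C)c(C)c(OC)c(C(=O)CCC)c3O[Si](C)(C)C)c(O[Si](C)(C)C)c(C(=O)[C@@H](C)CC)c2O[Si](C)(C)C)c(O[Si](C)(C)C)c(C)c1OC
A1 | alternative 1 | (S)-1-[2,4-bis(benzyloxy)-6-hydroxyphenyl]-2-methylbutan-1-one | CC[C@H](C)C(=O)c1c(O)cc(OCc2ccccc2)cc1OCc1ccccc1
A2 | alternative 1 | 3,5-bis(benzyloxy)-2-(trimethylsilyl)phenyl trifluoromethanesulfonate | C[Si](C)(C)c1c(OS(=O)(=O)C(F)(F)F)cc(OCc2ccccc2)cc1OCc1ccccc1
A3 | alternative 1 | (S)-2-methylbutanoic acid | CC[C@H](C)C(=O)O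
A4 | alternative 2 | (2S)-1-{3,5-bis[3-(1-(tert-butyldimethylsilyloxy)butyl)-6-hydroxy-4-methoxy-5-methyl-2-(triisopropylsilyloxy)benzyl]-2,4,6-tris(methoxymethoxy)phenyl}-2-methylbutan-1-one | CC[C@H](C)C(=O)c1c(OCOC)c(Cc2c(O)c(C)c(OC)c(C(O[Si](C)(C)C(C)(C)C)CCC)c2O[Si](C(C)C)(C(C)C)C(C)C)c(OCOC)c(Cc2c(O)c(C)c(OC)c(C(O[Si](C)(C)C(C)(C)C)CCC)c2O[Si](C(C)C)(C(C)C)C(C)C)c1OCOC
A5 | alternative 2 | 1-methoxypropyne | CC#COC
A6 | alternative 3 | 2,4-bis({3-[1-(tert-butyldimethylsilyloxy)butyl]-4-methoxy-2,6-bis(methoxymethoxy)-5-methylphenyl}methyl)-3,5-bis(triisopropylsilyloxy)phenol | Oc1cc(O[Si](C(C)C)(C(C)C)C(C)C)c(Cc2c(OCOC)c(C)c(OC)c(C(O[Si](C)(C)C(C)(C)C)CCC)c2OCOC)c(O[Si](C(C)C)(C(C)C)C(C)C)c1Cc1c(OCOC)c(C)c(OC)c(C(O[Si](C)(C)C(C)(C)C)CCC)c1OCOC
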